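**Assumption (one line):** the SMILES is taken exactly as written: it specifies (1S,2S,4R,5S,6R), a trans-fused bicycle (H-1/H-5 trans) with H-1/H-2 cis and H-5/H-6 cis, and this isomer is the one made (the C-4 anomer shown has OH trans to C-6 and equilibrates with its epimer).

**Retrosynthetic overview** (3,7-dioxabicyclo[3.3.0]octane numbering: C-1/C-5 ring fusion, C-2/C-6 aryl carbons, C-4 lactol carbon)
1. Lactol (C-4) ⇐ trans-fused bicyclic γ-lactone by DIBAL, which also removes both aryl pivalates (last step).
2. Tetrahydrofuran ring ⇐ O-7–C-8 bond by intramolecular O-alkylation of a lactone diol. An aldol-type C–C closure onto the lactone enolate can only give the cis ring fusion, so the ring is closed through oxygen after the aldol has set the carbon centres.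
3. Diol ⇐ cis-hydroxymethyl lactone + O-pivaloylvanillin by an anti-selective boron aldol of the lactone (sets C-5 and C-6; C-5 trans to the C-1 substituent gives the trans fusion).
4. cis-Lactone ⇐ succinate imide + O-pivaloylvanillin by an Evans Mg-catalysed anti-aldol and lactonisation (sets C-1 and C-2), then reductive removal of the auxiliary.
5. Ring order: lactone ring (C-2/O-3/C-4) first, tetrahydrofuran ring (C-6/O-7/C-8) second, lactol last.

ArP = 3-methoxy-4-(pivaloyloxy)phenyl.

**Step 1**
Reactants: 1 vanillin
Product: 2 4-formyl-2-methoxyphenyl pivalate (O-pivaloylvanillin)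
Conditions: PivCl, Et3N, DMAP (cat.), CH2Cl2, 0 °C → rt
Reagents that add atoms: pivaloyl chloride, CC(C)(C)C(Cl)=O
Why: DMAP-catalysed O-acylation; the aryl pivalate survives the later amine, borohydride, boron-aldol and triflation steps, makes the benzylic C–O bonds less prone to ionise, and is removed by DIBAL in the last step.

**Step 2**
Reactants: 3 (S)-4-benzyloxazolidin-2-one; 4 methyl 4-chloro-4-oxobutanoate
Product: 5 methyl 4-[(4S)-4-benzyl-2-oxooxazolidin-3-yl]-4-oxobutanoate
Conditions: n-BuLi, THF, −78 °C; then 4, −78 → 0 °C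
Reagents that add atoms: none
Why: N-acylation of the lithiated Evans auxiliary by the acid chloride, which reacts far faster than the methyl ester.

**Step 3**
Reactants: 5; 2
Product: 6 (4S)-4-benzyl-3-{[(2S,3R)-2-ArP-5-oxotetrahydrofuran-3-yl]carbonyl}oxazolidin-2-one (cis lactone)
Conditions: MgCl2 (0.2 equiv), Et3N, TMSCl, EtOAc, rt; then TFA, MeOH/CH2Cl2, rt; PPTS (cat.), toluene, 50 °C
Reagents that add atoms: none (TMSCl gives a transient O-TMS ether that is cleaved in the acid stage)
Why: Evans magnesium-halide-catalysed anti-aldol: the chelated (Z)-Mg enolate is attacked on the face opposite the benzyl group (same sense as Evans alkylation) through a boat transition state, giving the anti adduct (α-carbon R = future C-1, carbinol S = future C-2); acid then removes the TMS group and the γ-hydroxy ester lactonises with loss of MeOH to the cis-4,5-disubstituted lactone.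

**Step 4**
Reactants: 6
Product: 7 (4S,5S)-4-(hydroxymethyl)-5-ArP-dihydrofuran-2(3H)-one (cis)
Conditions: NaBH4, THF/H2O (4:1), 0 °C; pH 7 buffer quench
Reagents that add atoms: none
Why: Reductive cleavage of the N-acyloxazolidinone: the imide carbonyl is far more electrophilic than the γ-lactone or the hindered aryl ester, so only it is reduced to CH2OH, and the cold, short, buffered work-up avoids epimerisation or translactonisation.

**Step 5**
Reactants: 7; 2
Product: 8 (3S,4S,5S)-3-[(R)-hydroxy(ArP)methyl]-4-(hydroxymethyl)-5-ArP-dihydrofuran-2(3H)-one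
Conditions: c-Hex2BOTf (2.3 equiv), Et3N (3 equiv), CH2Cl2, −78 °C; 2, −78 → 0 °C; pH 7 buffer, MeOH, 30% H2O2, 0 °C
Reagents that add atoms: none
Why: Boron aldol of the lactone: the primary OH is masked in situ as its borinate, and the ring-fixed (E)-enol borinate reacts through a Zimmerman–Traxler chair on the face opposite the cis CH2O[B] and aryl groups, so the new C-5 substituent is trans to C-8 and the aldol is anti (C-6 R).

**Step 6**
Reactants: 8
Product: 9 (1S,2S,5S,6R)-2,6-bis(ArP)-3,7-dioxabicyclo[3.3.0]octan-4-one (trans-fused)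
Conditions: Tf2O (1.05 equiv), 2,6-di-tert-butyl-4-methylpyridine, CH2Cl2, −78 → 0 °C (rt if slow)
Reagents that add atoms: none
Why: Selective triflation of the primary alcohol followed by intramolecular Williamson-type 5-exo-tet SN2 by the benzylic hydroxyl; the displaced carbon (C-8) is CH2, so C-6 is retained and the trans ring fusion is dictated by the existing trans C-1/C-5 centres.

**Step 7**
Reactants: 9
Product: 10 (1S,2S,4R,5S,6R)-2,6-bis(4-hydroxy-3-methoxyphenyl)-3,7-dioxabicyclo[3.3.0]octan-4-ol
Conditions: DIBAL-H (6.5 equiv), CH2Cl2, −78 °C; MeOH at −78 °C, then aq. Rochelle salt (pH 7)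
Reagents that add atoms: none
Why: DIBAL partial reduction stops at the aluminium hemiacetal at −78 °C (lactone → lactol) and reductively cleaves both aryl pivalates; the anomeric hydroxyl settles trans to the C-5 substituent (4R) by anomeric equilibration.

**Compound list**
1 | vanillin | COc1cc(C=O)ccc1O | starting material
2 | 4-formyl-2-methoxyphenyl pivalate | COc1cc(C=O)ccc1OC(=O)C(C)(C)C | intermediate
3 | (S)-4-benzyloxazolidin-2-one | O=C1N[C@@H](Cc2ccccc2)CO1 | starting material
4 | methyl 4-chloro-4-oxobutanoate | COC(=O)CCC(Cl)=O | starting material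
5 | methyl 4-[(4S)-4-benzyl-2-oxooxazolidin-3-yl]-4-oxobutanoate | COC(=O)CCC(=O)N1C(=O)OC[C@@H]1Cc1ccccc1 | intermediate
6 | (4S)-4-benzyl-3-{[(2S,3R)-2-ArP-5-oxotetrahydrofuran-3-yl]carbonyl}oxazolidin-2-one | COc1cc([C@H]2OC(=O)C[C@H]2C(=O)N3C(=O)OC[C@@H]3Cc3ccccc3)ccc1OC(=O)C(C)(C)C | intermediate
7 | (4S,5S)-4-(hydroxymethyl)-5-ArP-dihydrofuran-2(3H)-one | COc1cc([C@H]2OC(=O)C[C@H]2CO)ccc1OC(=O)C(C)(C)C | intermediate
8 | (3S,4S,5S)-3-[(R)-hydroxy(ArP)methyl]-4-(hydroxymethyl)-5-ArP-dihydrofuran-2(3H)-one | COc1cc([C@H]2OC(=O)[C@H]([C@@H](O)c3ccc(OC(=O)C(C)(C)C)c(OC)c3)[C@H]2CO)ccc1OC(=O)C(C)(C)C | intermediate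
9 | (1S,2S,5S,6R)-2,6-bis(ArP)-3,7-dioxabicyclo[3.3.0]octan-4-one | COc1cc([C@H]2OC(=O)[C@H]3[C@H]2CO[C@H]3c2ccc(OC(=O)C(C)(C)C)c(OC)c2)ccc1OC(=O)C(C)(C)C | intermediate
10 | (1S,2S,4R,5S,6R)-2,6-bis(4-hydroxy-3-methoxyphenyl)-3,7-dioxabicyclo[3.3.0]octan-4-ol | COc1cc([C@H]2O[C@@H](O)[C@H]3[C@H]2CO[C@H]3c2ccc(O)c(OC)c2)ccc1O | target

**Totals**
Total steps: 7.
Longest linear sequence: 6 steps (2 → 3 → 4 → 5 → 6 → 7; the vanillin line 1 → 3 → 4 → 5 → 6 → 7 is the same length). Aldehyde 2 enters twice, at steps 3 and 5.

**Three steps most likely to fail**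
1. Step 7. The product is a strained trans-fused hemiacetal and may open to the hydroxy-aldehyde, epimerise at C-5 to the cis-fused lactol, or be over-reduced. Fallback: carry the phenols as TBS ethers instead of pivalates, trap the DIBAL intermediate in situ as the anomeric acetate (Ac2O, pyridine, DMAP, −78 °C), and release the lactol and phenols only at the end under buffered, near-neutral conditions.
2. Step 6. Closing a trans-fused bicyclic lactone may be slow, letting triflate elimination or attack by the lactone carbonyl compete. Fallback: open the lactone of 8 to the Weinreb amide, close the now unstrained monocyclic tetrahydrofuran by the same triflate displacement, and form the lactol ring last by DIBAL reduction of the amide to the aldehyde, which is captured by the C-2 hydroxyl.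
3. Step 5. The anti/syn ratio at C-6 may be poor. Fallback: make the syn aldol deliberately (Ti or Zr enolate of O-TBS-protected 7), mesylate the benzylic carbinol, and close the ring with inversion at C-6 by the C-8 alkoxide released with TBAF; this reaches the same lactone 9.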